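**Strategy.** Ring B is closed last, at its most congested bond, C9–C10. The C6–C7–C8 triol is read as a C7 ketone flanked by its two α-carbons. The same carbonyl, conjugated with C8=C9, makes C9 the acceptor for a tertiary radical at C10. The key step is a hydrogen-atom-transfer-initiated 6-endo radical conjugate addition of a monocyclic (E)-enone that carries one stereocentre (C5). In one operation it forms ring B, the quaternary C10 and C9 as a trans-decalin. It leaves the C7 ketone, from which O8 and O6 are delivered to the open α-face and C7 is then reduced. The precursor comes from two fragments in four steps.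

Key step: step 5

Assumption: 2,4,4-trimethylcyclohex-2-en-1-one (1) is taken as commercially available.
Remark: labdane numbering is used for all compounds. Ring A is C1–C5 and C10; ring B is C5–C10; the side chain is C11–C16; C17 sits on C8, C18/C19 on C4 and C20 on C10. β is the face of C20.

Step 1
Reactants: 1 2,4,4-trimethylcyclohex-2-en-1-one
Product: 2 (1R)-2,4,4-trimethylcyclohex-2-en-1-ol
Conditions: (S)-Me-CBS (10 mol %), BH3·SMe2, THF, −20 °C; MeOH
Reagents that add atoms: none
Why: Corey–Bakshi–Shibata reduction, in which the oxazaborolidine binds the ketone away from the larger α-methylalkenyl flank so that hydride reaches one face only and sets the carbinol carbon (labdane C1) as R, with clean 1,2-selectivity.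

Step 2
Reactants: 2 (1R)-2,4,4-trimethylcyclohex-2-en-1-ol
Product: 4 N,N-dimethyl-2-[(1S)-2,6,6-trimethylcyclohex-2-en-1-yl]acetamide, via ketene N,O-acetal 3 (not isolated)
Conditions: MeC(OMe)2NMe2 (3 equiv), xylene, 140 °C, MeOH distilled off
Reagents that add atoms: N,N-dimethylacetamide dimethyl acetal CC(OC)(OC)N(C)C
Why: Eschenmoser–Claisen rearrangement, suprafacial across the ring, so the C1–O stereocentre is traded for the C5–C6 bond on the same β-face next to the gem-dimethyl carbon, and the alkene moves to C1=C10, where the key step needs it.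

Step 3
Reactants: 5 pent-3-yn-1-ol
Product: 7 (3E)-4-iodopent-3-en-1-ol, via alkenylzirconocene 6 (not isolated)
Conditions: Cp2Zr(H)Cl (2.3 equiv), THF, rt to 40 °C; I2, 0 °C; H2O
Reagents that add atoms: iodine II; zirconocene chloride hydride [H][Zr](Cl)(C1C=CC=C1)C1C=CC=C1 (zirconium only in 6)
Why: Hydrozirconation–iodinolysis, in which syn addition of Zr–H, equilibration by excess Schwartz reagent to the less hindered methyl-bearing carbon and iodinolysis with retention should give the E-iodide.

Step 4
Reactants: 7 (3E)-4-iodopent-3-en-1-ol; 4 N,N-dimethyl-2-[(1S)-2,6,6-trimethylcyclohex-2-en-1-yl]acetamide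
Product: 10 (3E)-6-hydroxy-3-methyl-1-[(1S)-2,6,6-trimethylcyclohex-2-en-1-yl]hex-3-en-2-one, via dilithio reagent 8 (not isolated), via tetrahedral adduct 9 (not isolated)
Conditions: 7, t-BuLi (3.1 equiv), Et2O, −78 °C; 4, −78 to 0 °C; H2O
Reagents that add atoms: tert-butyllithium [Li]C(C)(C)C (lithium only in 8 and 9)
Why: Iodine–lithium exchange with retention of alkene geometry, then acylation of the alkenyllithium by a tertiary amide whose tetrahedral adduct survives until the quench, so the reaction stops at the (E)-enone (C11 trans to C7).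

Step 5
Reactants: 10 (3E)-6-hydroxy-3-methyl-1-[(1S)-2,6,6-trimethylcyclohex-2-en-1-yl]hex-3-en-2-one
Product: 13 12-hydroxy-13,14,15,16-tetranorlabdan-7-one (trans-decalin; 5α-H, 10β-CH3, 9β-CH2CH2OH, 8α-CH3), via C10 radical 11 (not isolated), via C8 radical 12 (not isolated)
Conditions: Fe(acac)3 (30 mol %), PhSiH3 (2.5 equiv, slow addition), EtOH, 60 °C, 0.01 M, Ar
Reagents that add atoms: none
Why: An iron hydride formed from Fe(acac)3 and PhSiH3 transfers H• to C1 of the electron-rich C1=C10 alkene (Markovnikov), the nucleophilic tertiary radical 11 adds to C9, the β-carbon of the enone, and the α-keto radical 12 is reduced and protonated by ethanol. The closest known reaction type is the intramolecular MHAT reductive olefin coupling (Giese-type conjugate addition), which is established for making quaternary carbons next to substituted carbons. Ring B closes 6-endo-trig because the carbonyl lies inside the tether and the enone reacts from its preferred s-trans form, whereas 5-exo attack at C8 would hit the methyl-bearing α-carbon against the polarity of the acceptor. C10 is controlled by C5: in the chair-like transition state C5–C6 is equatorial on ring A and C9 bonds to the α-lobe while C20 swings axial (trans-decalin, as in the second closure of radical polyene cyclizations), since β-attack would place the whole enone 1,3-diaxial to the axial C4 methyl. C9 is controlled by the E geometry of C8=C9, which holds C11 anti to C7 and hence equatorial (β), while C8 should settle as the equatorial methyl epimer and is planarised again in step 8. The step needs hydrogen transfer to the ring alkene and not to the enone, which the higher electron density and open C1–H terminus of the donor secure, and it needs cyclization to beat reduction, which the matched polarity and the low stationary hydride concentration secure.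

Step 6
Reactants: 13 12-hydroxy-13,14,15,16-tetranorlabdan-7-one
Product: 14 7-oxo-13,14,15,16-tetranorlabdan-12-al
Conditions: Dess–Martin periodinane, CH2Cl2, 0 °C to rt
Reagents that add atoms: none
Why: Dess–Martin oxidation of the primary alcohol under neutral conditions, which leaves the ketone and the ring stereocentres untouched; because no 8-OH is present yet, a free aldehyde and not a lactol is obtained.

Step 7
Reactants: 14 7-oxo-13,14,15,16-tetranorlabdan-12-al
Product: 15 (12Z)-13-iodo-14,15-dinorlabd-12-en-7-one
Conditions: EtPPh3I, n-BuLi, THF, rt; I2, −78 °C; NaHMDS, −20 °C; 14, −78 °C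
Reagents that add atoms: ethyltriphenylphosphonium iodide CC[P+](c1ccccc1)(c1ccccc1)c1ccccc1.[I-]; iodine II
Why: Stork–Zhao-type Wittig olefination with the non-stabilised α-iodoethylidene ylide, whose kinetic addition should give the Z-iodoalkene (I cis to C11), the aldehyde reacting far faster than the hindered C7 ketone.

Step 8
Reactants: 15 (12Z)-13-iodo-14,15-dinorlabd-12-en-7-one
Product: 18 (12Z)-8α-hydroxy-13-iodo-14,15-dinorlabd-12-en-7-one, via silyl enol ether 16 (not isolated), via 8-silyloxy ketone 17 (not isolated)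
Conditions: TMSOTf, Et3N, CH2Cl2, 0 °C to rt (equilibrating); hexane, filter, concentrate; mCPBA (1.05 equiv), CH2Cl2, −20 °C; HF·pyridine, THF, 0 °C
Reagents that add atoms: trimethylsilyl triflate C[Si](C)(C)OS(=O)(=O)C(F)(F)F (silicon only in 16 and 17); mCPBA O=C(OO)c1cccc(Cl)c1
Why: Rubottom oxidation, in which equilibrating silylation should favour the more substituted C7=C8 enol ether (the C6=C7 isomer suffers from the clash of C6–H with the equatorial C4 methyl) and the peracid attacks the α-face because C20 and C11 cover the β-face, setting C8 with OH α and CH3 β.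

Step 9
Reactants: 18 (12Z)-8α-hydroxy-13-iodo-14,15-dinorlabd-12-en-7-one
Product: 21 (12Z)-6α-acetoxy-8α-hydroxy-13-iodo-14,15-dinorlabd-12-en-7-one, via bis-silyl enol ether 19 (not isolated), via silylated acetate 20 (not isolated)
Conditions: TMSOTf (3 equiv), Et3N, CH2Cl2, 0 °C to rt; hexane, filter, concentrate; Pb(OAc)4, CH2Cl2, −20 to 0 °C; HF·pyridine, THF, 0 °C
Reagents that add atoms: trimethylsilyl triflate C[Si](C)(C)OS(=O)(=O)C(F)(F)F (silicon only in 19 and 20); lead(IV) acetate CC(=O)O[Pb](OC(C)=O)(OC(C)=O)OC(C)=O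
Why: Lead(IV) acetate oxidation of a silyl enol ether (Rubottom acetoxylation), where only C6 can enolise once C8 is quaternary, the same silylation masks the 8-OH against ketol cleavage, and acetate arrives on the α-face below the two axial methyls (C19, C20) to give the equatorial 6α-acetate, which is also the thermodynamic epimer.

Step 10
Reactants: 21 (12Z)-6α-acetoxy-8α-hydroxy-13-iodo-14,15-dinorlabd-12-en-7-one
Product: 22 (12Z)-6α-acetoxy-8α-hydroxylabda-12,14-dien-7-one
Conditions: Bu3SnCH=CH2, Pd2(dba)3 (5 mol %), AsPh3, CuI (cat.), NMP, rt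
Reagents that add atoms: tributyl(vinyl)stannane C=C[Sn](CCCC)(CCCC)CCCC
Why: Stille coupling, which proceeds with retention at the alkenyl iodide under neutral conditions, so the 12Z geometry, the α-acetoxy ketone and the tertiary ketol should survive; the oxidation-sensitive diene appears only after all oxidations.

Step 11
Reactants: 22 (12Z)-6α-acetoxy-8α-hydroxylabda-12,14-dien-7-one
Product: 23 (12Z)-6α-acetoxylabda-12,14-diene-7β,8α-diol (5S,6R,7S,8S,9R,10S; target)
Conditions: NaBH4, CeCl3·7H2O, MeOH, −78 to −40 °C
Reagents that add atoms: none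
Why: Luche reduction, in which hydride should add along the axial α-trajectory because the axial 8β-methyl blocks the β-face, giving the equatorial 7β-alcohol, while the cold, non-basic medium suppresses 6→7 acetyl migration and leaves ester and diene untouched.

**Compound list**
1 | 2,4,4-trimethylcyclohex-2-en-1-one | O=C1CCC(C)(C)C=C1C | starting material
2 | (1R)-2,4,4-trimethylcyclohex-2-en-1-ol | O[C@@H]1CCC(C)(C)C=C1C | intermediate
3 | N,N-dimethyl-1-{[(1R)-2,4,4-trimethylcyclohex-2-en-1-yl]oxy}ethenamine (ketene N,O-acetal) | C=C(N(C)C)O[C@@H]1CCC(C)(C)C=C1C | intermediate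
4 | N,N-dimethyl-2-[(1S)-2,6,6-trimethylcyclohex-2-en-1-yl]acetamide | CN(C)C(=O)C[C@@H]1C(C)=CCCC1(C)C | intermediate
5 | pent-3-yn-1-ol | CC#CCCO | starting material
6 | (E)-alkenylzirconocene chloride of 5, O-zirconated | C/C(=C\CCO[Zr](Cl)(C1C=CC=C1)C1C=CC=C1)[Zr](Cl)(C1C=CC=C1)C1C=CC=C1 | intermediate
7 | (3E)-4-iodopent-3-en-1-ol | OCC/C=C(\C)I | intermediate
8 | lithium (3Z)-4-lithiopent-3-en-1-olate | [Li]OCC/C=C(\C)[Li] | intermediate
9 | dilithium hemiaminal adduct of 8 and 4 (C7 unassigned) | [Li]OCC/C=C(\C)C(O[Li])(N(C)C)C[C@@H]1C(C)=CCCC1(C)C | intermediate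
10 | (3E)-6-hydroxy-3-methyl-1-[(1S)-2,6,6-trimethylcyclohex-2-en-1-yl]hex-3-en-2-one | OCC/C=C(\C)C(=O)C[C@@H]1C(C)=CCCC1(C)C | intermediate
11 | tertiary C10 radical from 10 | OCC/C=C(\C)C(=O)C[C@@H]1[C](C)CCCC1(C)C | intermediate
12 | cyclised C8 α-keto radical | OCC[C@H]1[C](C)C(=O)C[C@H]2C(C)(C)CCC[C@@]21C | intermediate
13 | 12-hydroxy-13,14,15,16-tetranorlabdan-7-one (8α-CH3) | OCC[C@H]1[C@H](C)C(=O)C[C@H]2C(C)(C)CCC[C@@]21C | intermediate
14 | 7-oxo-13,14,15,16-tetranorlabdan-12-al | O=CC[C@H]1[C@H](C)C(=O)C[C@H]2C(C)(C)CCC[C@@]21C | intermediate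
15 | (12Z)-13-iodo-14,15-dinorlabd-12-en-7-one | I/C(C)=C\C[C@H]1[C@H](C)C(=O)C[C@H]2C(C)(C)CCC[C@@]21C | intermediate
16 | (12Z)-13-iodo-7-(trimethylsilyloxy)-14,15-dinorlabda-7,12-diene | I/C(C)=C\C[C@H]1C(C)=C(O[Si](C)(C)C)C[C@H]2C(C)(C)CCC[C@@]21C | intermediate
17 | (12Z)-13-iodo-8α-(trimethylsilyloxy)-14,15-dinorlabd-12-en-7-one | I/C(C)=C\C[C@H]1[C@](C)(O[Si](C)(C)C)C(=O)C[C@H]2C(C)(C)CCC[C@@]21C | intermediate
18 | (12Z)-8α-hydroxy-13-iodo-14,15-dinorlabd-12-en-7-one | I/C(C)=C\C[C@H]1[C@](C)(O)C(=O)C[C@H]2C(C)(C)CCC[C@@]21C | intermediate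
19 | (12Z)-13-iodo-7,8α-bis(trimethylsilyloxy)-14,15-dinorlabda-6,12-diene | I/C(C)=C\C[C@H]1[C@](C)(O[Si](C)(C)C)C(O[Si](C)(C)C)=C[C@H]2C(C)(C)CCC[C@@]21C | intermediate
20 | (12Z)-6α-acetoxy-13-iodo-8α-(trimethylsilyloxy)-14,15-dinorlabd-12-en-7-one | I/C(C)=C\C[C@H]1[C@](C)(O[Si](C)(C)C)C(=O)[C@H](OC(C)=O)[C@H]2C(C)(C)CCC[C@@]21C | intermediate
21 | (12Z)-6α-acetoxy-8α-hydroxy-13-iodo-14,15-dinorlabd-12-en-7-one | I/C(C)=C\C[C@H]1[C@](C)(O)C(=O)[C@H](OC(C)=O)[C@H]2C(C)(C)CCC[C@@]21C | intermediate
22 | (12Z)-6α-acetoxy-8α-hydroxylabda-12,14-dien-7-one | C=C/C(C)=C\C[C@H]1[C@](C)(O)C(=O)[C@H](OC(C)=O)[C@H]2C(C)(C)CCC[C@@]21C | intermediate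
23 | (12Z)-6α-acetoxylabda-12,14-diene-7β,8α-diol (CNP0138393.1) | C=C/C(C)=C\C[C@H]1[C@](C)(O)[C@@H](O)[C@H](OC(C)=O)[C@H]2C(C)(C)CCC[C@@]21C | target

**Total step count:** 11
**Longest linear sequence:** 10 (steps 1, 2, 4–11)

**Steps most likely to fail**

**Step 5.** Several processes could undermine the cyclization:
- hydrogen-atom transfer to the enone instead of the ring alkene;
- reversible transfer that walks the ring alkene to C5=C10 and so erases C5;
- reduction of the C10 radical before it cyclises;
- closure through the β-lobe to the cis-decalin.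

The fallback sets out from 10 and returns at 13. It separates radical generation from the reductant. Markovnikov hydrochlorination of the ring alkene (HCl–DMPU/AcOH, CH2Cl2, −20 °C, fast ion-pair collapse) would give the tertiary C10 chloride F1, and either C10 epimer serves. Slow addition of (Me3Si)3SiH/AIBN in refluxing toluene would then form the same C10 radical by chlorine abstraction. This is a classical chain Giese cyclization with no metal hydride present, so the enone cannot be reduced and the alkene cannot isomerise.

**Step 8.** Enolisation could run toward C6 instead of C8, or the oxidant could show poor facial discrimination. The fallback sets out from 15 and returns at 20. It reverses the order of the two oxygenations so that the competing site is consumed first.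
- Kinetic silylation (LiHMDS, TMSCl, THF, −78 °C) would give the C6=C7 silyl enol ether F2.
- Pb(OAc)4 would convert F2 into the 6α-acetoxy ketone F3.
- In F3 the remaining C6–H is axial and buried under C19 and C20, so TMSOTf/Et3N should now give the C7=C8 silyl enol ether F4.
- mCPBA would oxidise F4 from the α-face to 20, which is desilylated to 21 as in step 9.

**Step 7.** The risks are enolisation of the aldehyde by the basic ylide, loss of iodine from the ylide, or erosion of the Z geometry. The fallback sets out from 14 and returns at 15. It builds the trisubstituted alkene by sequential substitution and not by olefination.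
- Ramirez dibromoolefination (CBr4, PPh3, CH2Cl2, 0 °C) would give the 1,1-dibromoalkene F5.
- Pd-catalysed Negishi monomethylation, selective for the bromide trans to C11 (Me2Zn, PdCl2(DPEphos), THF), would give the (Z)-bromoalkene F6.
- Copper-catalysed halogen exchange with retention (NaI, CuI, N,N′-dimethylcyclohexane-1,2-diamine, dioxane, 110 °C) would deliver 15.

**Further compounds**
F1 | step 5 | (3E)-1-[(1S)-2-chloro-2,6,6-trimethylcyclohexyl]-6-hydroxy-3-methylhex-3-en-2-one (C10 epimers) | OCC/C=C(\C)C(=O)C[C@@H]1C(C)(Cl)CCCC1(C)C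
F2 | step 8 | (12Z)-13-iodo-7-(trimethylsilyloxy)-14,15-dinorlabda-6,12-diene | I/C(C)=C\C[C@H]1[C@H](C)C(O[Si](C)(C)C)=C[C@H]2C(C)(C)CCC[C@@]21C
F3 | step 8 | (12Z)-6α-acetoxy-13-iodo-14,15-dinorlabd-12-en-7-one | I/C(C)=C\C[C@H]1[C@H](C)C(=O)[C@H](OC(C)=O)[C@H]2C(C)(C)CCC[C@@]21C
F4 | step 8 | (12Z)-6α-acetoxy-13-iodo-7-(trimethylsilyloxy)-14,15-dinorlabda-7,12-diene | I/C(C)=C\C[C@H]1C(C)=C(O[Si](C)(C)C)[C@H](OC(C)=O)[C@H]2C(C)(C)CCC[C@@]21C
F5 | step 7 | 13,13-dibromo-14,15,16-trinorlabd-12-en-7-one | BrC(Br)=CC[C@H]1[C@H](C)C(=O)C[C@H]2C(C)(C)CCC[C@@]21C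
F6 | step 7 | (12Z)-13-bromo-14,15-dinorlabd-12-en-7-one | Br/C(C)=C\C[C@H]1[C@H](C)C(=O)C[C@H]2C(C)(C)CCC[C@@]21C
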